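| flask | starting material | capture agent | remark | time |
|---|---|---|---|---|
| zeta | 0.16 M | 0.16 M | run made earlier |  |
| gamma | 0.080 M | 0.16 M | run made earlier |  |
| theta | 0.32 M | 0.16 M | run made earlier |  |
| eta | 0.16 M | 0.32 M | run made earlier |  |
| south | 0.16 M | 0.160 M | a single well-mixed tank run continuously and read at steady state, 30 h in it on average |  |
| west | 0.16 M | 0.160 M | a closed flask charged with all of it at once and left for 30 h | 30 h |
| north-east | 0.16 M (fed, over 24.0 h) | 0.160 M | a stirred flask in which starting material is dosed at a steady rate over 24.0 h without added volume, worked up at 30 h | 30 h |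

| run | time / h | target / % | trapped intermediate / % |
|---|---|---|---|
| zeta | 6.00 | 0 | 23.0 |
| zeta | 12.0 | 2.0 | 38.3 |
| zeta | 20.0 | 5.4 | 48.2 |
| zeta | 25.0 | 6.9 | 51.9 |
| zeta | 30.0 | 10.5 | 54.8 |
| gamma | 3.00 | 0.1 | 9.9 |
| gamma | 10.0 | 1.2 | 36.7 |
| gamma | 15.0 | 2.9 | 48.0 |
| gamma | 25.0 | 6.7 | 58.0 |
| gamma | 40.0 | 12.8 | 63.8 |
| theta | 3.00 | 0.2 | 9.5 |
| theta | 5.00 | 0 | 15.6 |
| theta | 10.0 | 0.9 | 28.6 |
| theta | 20.0 | 5.7 | 38.5 |
| theta | 40.0 | 14.8 | 43.7 |
| eta | 3.00 | 0 | 18.4 |
| eta | 10.0 | 1.2 | 56.2 |
| eta | 15.0 | 2.9 | 66.8 |
| eta | 25.0 | 5.5 | 74.3 |
| eta | 40.0 | 9.2 | 78.7 |

(each reading ± 0.5 percentage points)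

- the set-up with the highest share of target in all that became target or trapped intermediate, at the outlet or at the end ("none" if the first two lie within 2 percentage points) (south / west / north-east / none)
- share of target in all that became target or trapped intermediate, at the outlet or at the end, south
- share of target in all that became target or trapped intermediate, at the outlet or at the end, west
- share of target in all that became target or trapped intermediate, at the outlet or at the end, north-east

- the stated concentrations are those of everything mixed, before any reaction; amounts are the same in each set-up
- the feed brings no volume worth counting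
- the earlier runs were made in a closed, stirred flask

Time is where these set-ups part, since they receive the same charge, so we carry one quantity: the mean age, the average time a portion of starting material has spent in the vessel when it is read. In the dosed north-east flask, a steady feed over 24.0 h and work-up at 30 h give a mean age of 18.0 h. West is 30 h old, and the south tank has the same figure as its average residence time.

What does west give? It repeats the zeta recipe, whose reading at 30.0 h gives a share of 16.1%, with its scatter.

Does north-east stand lower? Its mean age is younger than west's, and the zeta reading at 20.0 h, a little older than 18.0 h, gives 10.1%. We therefore expect about that or somewhat less.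

Does south equal west, then? We reckon not, because its ages are spread around the mean. In zeta, target gained 2.0% by 12.0 h but 5.1 percentage points over the last 10.0 h. Trapped intermediate went the other way: its first 12.0 h brought 38.3%, more than the 6.6 points of its last 10.0 h. In the south tank, spread ages should thus lower trapped intermediate, whose old portions add little, while the old portions win back part of the target that the young ones lack, which puts south above west. This gives a direction, not a size.

The forecast gives 18.5% for south, 15% for west and 8% for north-east, where it sees “high capture agent and young intermediate”; its choice is south.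

    starting material → intermediate A (k = 0.00990 min⁻¹)
    intermediate A → intermediate B (k = 5.00 × 10⁻⁴ min⁻¹)
    intermediate B → target (k = 3.30 × 10⁻⁴ min⁻¹)
    intermediate A + capture agent → trapped intermediate (k = 0.00760 L mol⁻¹ min⁻¹)
    2 starting material → self-condensation product (k = 4.70 × 10⁻⁴ L mol⁻¹ min⁻¹)
    intermediate B → decomposed reagent (k = 7.60 × 10⁻⁵ min⁻¹)

South gives 18.8%, west 14.7% and north-east 9.23%, so south leads. West left to 42.4 h has moved by 5 points to 19.7%, above south, and the order would turn. West held to 20.0 h has moved down by 5 points to 9.70%, close to north-east at mean age 18.0 h. Left until 300 h, north-east has a mean age of 288 h, which is 0.960 of west's instead of 0.600, and west and north-east stand at 34.0% and 34.0%.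

The readings stem from a simulated flask on assumed constants; noise was put on by code.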